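Slowness is where I begin: I ask at which step of this flask's round the catalyst queues, and what share stands in that queue.

substrate 48 mM; reagent 144 mM; free catalyst 6.2 mM

    reagent + free catalyst → catalyst intermediate A (k1 = 0.0077 M⁻¹ s⁻¹)
    substrate + catalyst intermediate A ⇌ catalyst intermediate B (K2 = 41 M⁻¹, k2 = 0.054 M⁻¹ s⁻¹)
    catalyst intermediate B → free catalyst + product (k3 = 0.0083 s⁻¹)
    2 free catalyst ⇌ resting dimer, settled at all times (K4 = 110 M⁻¹)

- for a step with 2 of a species take k times the square, and two of it per event
- what is bound to the catalyst counts as converted
- a form made of two catalysts counts as two
- charge of substrate (flask): 48 mM

- the form that holds most of the catalyst when 10% of the substrate are converted (free catalyst / catalyst intermediate A / catalyst intermediate B / resting dimer)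
- its share of the catalyst then

At the charge, free catalyst loads at 4.0 h⁻¹. Catalyst intermediate A moves on at 9.3 h⁻¹, but catalyst intermediate B falls back at 4.74 h⁻¹ and goes on at 30 h⁻¹, so A leaves at a net 8.05 h⁻¹. Loading is the slowest passage. I fold this into the load number 0.496, the loading rate over the net leaving rate, which is catalyst intermediate A held per free catalyst in a steady round. It scales with the fraction of reagent left over the fraction of substrate left.

At the asked moment I take substrate at 90.0% and reagent at 96.7%, which gives 0.532, so free catalyst stands above A. With 0.243 of B per A, this one number puts 60.2% of the catalyst in free form. That is not enough, because the dimer adds a second number, twice K4 times the catalyst charge, 1.36. The balance then gives free catalyst 44.2%, less than before, and resting dimer 26.6%. My resting state is free catalyst.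

The forecast also says free catalyst, at 44% within 40% to 49%, since “the slow loading step and the slow A-to-B step leave A at about half of free catalyst”.

The simulation gives free catalyst at 44.5%, with the resting dimer at 27.0%. A later look in the same run gives a different answer: after 6.00 h this flask holds 65.1% as catalyst intermediate A against 24.7% as free catalyst. With substrate at 10% and reagent at 67%, the load number becomes 3.32 there. The reading of A per free catalyst in this flask is 2.64, and, each step taken net, A is then made faster than it leaves, by a factor of 1.26.

The constants used here come from no measurement; the rest is arithmetic.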